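**Assumption:** the target is the nagelamide A structure. The drawn centre is (S) by CIP (disubstituted aminoimidazolyl > monosubstituted aminoimidazolyl > CH2 > H). It is made as the free base, and compounds 5, 7, 9, 11, 13 and 16 are taken as purchasable. Only atom-contributing species are numbered; catalysts, solvents and water are not.

## Retrosynthetic overview

1. Target 18 ⇒ bis-amide 17: both 2-aminoimidazoles are carried as imidazo[1,2-a]pyrimidines and unmasked last by hydrazinolysis.
2. 17 ⇒ diamine 15 + 2 × acylating agent 16 (two amide bonds); 15 ⇒ 14 by acid deprotection.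
3. 14 ⇒ iodide 12 + alkenylboronate 13 (Suzuki coupling installs the (E)-aminopropenyl arm); 12 ⇒ aldehyde 10 by reductive amination.
4. 10 ⇒ enal 8 + imidazo[1,2-a]pyrimidine 9: a new iminium-catalysed asymmetric Friedel–Crafts alkylation forms the bis(heteroaryl)methine C–C bond and the only stereocentre.
5. Ring order: one imidazo[1,2-a]pyrimidine is built in step 1; the second (9) and the pyrroles are bought; no other ring is formed, and both pyrimidine rings are excised in the last step.

## Route

**Step 1**
Reactants: 1, 2-aminopyrimidine; 2, 1,1,3-trichloroacetone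
Product: 3, 2-(dichloromethyl)imidazo[1,2-a]pyrimidine
Conditions: DME, rt, 16 h; then EtOH, reflux, 2 h; NaHCO3 work-up
Reagents that add atoms: 2, 1,1,3-trichloroacetone, O=C(CCl)C(Cl)Cl
Why: Chichibabin-type imidazo-annulation: ring-N alkylation by the CH2Cl carbon, then condensation of the exocyclic NH2 with the ketone, puts CHCl2 at C2 and leaves C3–H.

**Step 2**
Reactants: 3, 2-(dichloromethyl)imidazo[1,2-a]pyrimidine
Product: 4, imidazo[1,2-a]pyrimidine-2-carbaldehyde
Conditions: CaCO3, H2O, reflux, 1–2 h
Reagents that add atoms: water, O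
Why: Hydrolysis of a heterobenzylic gem-dichloride to the aldehyde under buffered aqueous conditions.

**Step 3**
Reactants: 4, imidazo[1,2-a]pyrimidine-2-carbaldehyde; 5, N-iodosuccinimide
Product: 6, 3-iodoimidazo[1,2-a]pyrimidine-2-carbaldehyde
Conditions: NIS (1.1 equiv), MeCN, rt → 50 °C, dark
Reagents that add atoms: 5, N-iodosuccinimide, O=C1CCC(=O)N1I
Why: Electrophilic aromatic iodination at C3, the only nucleophilic carbon of this ring; the iodine later serves as both blocking group and cross-coupling handle.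

**Step 4**
Reactants: 6, 3-iodoimidazo[1,2-a]pyrimidine-2-carbaldehyde; 7, (triphenylphosphoranylidene)acetaldehyde
Product: 8, (2E)-3-(3-iodoimidazo[1,2-a]pyrimidin-2-yl)prop-2-enal
Conditions: 7 (1.15 equiv), toluene, 70 °C
Reagents that add atoms: 7, (triphenylphosphoranylidene)acetaldehyde, O=CC=P(c1ccccc1)(c1ccccc1)c1ccccc1
Why: Wittig two-carbon homologation with a stabilised ylide gives the (E)-enal from an electron-poor heteroaryl aldehyde.

**Step 5 (key step, new)**
Reactants: 8, (2E)-3-(3-iodoimidazo[1,2-a]pyrimidin-2-yl)prop-2-enal (1 equiv); 9, imidazo[1,2-a]pyrimidine (3 equiv)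
Product: 10, (3S)-3-(imidazo[1,2-a]pyrimidin-3-yl)-3-(3-iodoimidazo[1,2-a]pyrimidin-2-yl)propanal
Conditions: (2R,5R)-5-benzyl-2-tert-butyl-3-methylimidazolidin-4-one·TFA (20 mol %), CH2Cl2/i-PrOH 85:15, −40 → −20 °C, 48 h; short silica plug, used directly
Reagents that add atoms: none
Why: Proposed new method: an iminium-catalysed enantioselective Friedel–Crafts alkylation of an imidazo[1,2-a]pyrimidine (a masked 2-aminoimidazole) at C3 with a β-azolyl enal, in which the imidazolidinone condenses with 8 to an (E)-iminium with one π-face shielded by the benzyl group, C3 of 9 (terminus of the N4–C8a=N1–C2=C3 vinylogous amidine, where this ring undergoes halogenation, Mannich and Michael reactions) attacks the open face of the β-carbon, the Wheland cation rearomatises and enamine hydrolysis releases 10 with the catalyst not incorporated; the closest known reaction type is the MacMillan imidazolidinone-catalysed Friedel–Crafts addition of indoles, pyrroles and dialkylanilines (similar basicity to 9) to enals including cinnamaldehydes, whose facial model predicts (S)-10 from the (2R,5R) catalyst, while the C3 iodine of 8 prevents self- and over-alkylation.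

**Step 6**
Reactants: 10, the (3S)-aldehyde; 11, (R)-tert-butanesulfinamide
Product: 12, (R)-N-[(3S)-3-(imidazo[1,2-a]pyrimidin-3-yl)-3-(3-iodoimidazo[1,2-a]pyrimidin-2-yl)propyl]-2-methylpropane-2-sulfinamide
Conditions: 11 (1.2 equiv), Ti(OEt)4, THF, rt; then NaBH4, −40 → 0 °C
Reagents that add atoms: 11, (R)-tert-butanesulfinamide, CC(C)(C)[S@@](=O)N
Why: Ellman sulfinyl-imine formation and in-pot hydride reduction (reductive amination) turns CHO into protected CH2NH without ever placing a leaving group on that carbon (which the neighbouring ring N1 would displace), and the β-stereocentre is not enolisable.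

**Step 7**
Reactants: 12, the iodo sulfinamide; 13, tert-butyl N-[(2E)-3-(4,4,5,5-tetramethyl-1,3,2-dioxaborolan-2-yl)prop-2-en-1-yl]carbamate
Product: 14, tert-butyl N-[(2E)-3-{2-[(1S)-3-{[(R)-tert-butylsulfinyl]amino}-1-(imidazo[1,2-a]pyrimidin-3-yl)propyl]imidazo[1,2-a]pyrimidin-3-yl}prop-2-en-1-yl]carbamate
Conditions: 13 (1.5 equiv), Pd(dppf)Cl2 (5–10 mol %), K3PO4, 1,4-dioxane/H2O 5:1, 70 °C
Reagents that add atoms: 13, the (E)-alkenyl pinacol boronate, CC(C)(C)OC(=O)NC/C=C/B1OC(C)(C)C(C)(C)O1
Why: Suzuki–Miyaura coupling of a 3-iodoimidazo-azine with an (E)-alkenylboronate proceeds with retention of alkene geometry, and the mild base does not touch the non-acidic methine.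

**Step 8**
Reactants: 14, the Boc/sulfinyl-protected diamine
Product: 15, (2E)-3-{2-[(1S)-3-amino-1-(imidazo[1,2-a]pyrimidin-3-yl)propyl]imidazo[1,2-a]pyrimidin-3-yl}prop-2-en-1-amine (isolated as hydrochloride)
Conditions: 4 M HCl in dioxane, MeOH, 0 °C → rt
Reagents that add atoms: none
Why: Acidolysis removes the N-sulfinyl and Boc groups together; ionising the stereocentre would need a cation at a ring C2-methyl position, which is poorly stabilised, so no racemisation is expected.

**Step 9**
Reactants: 15, the diamine hydrochloride; 16, 2,2,2-trichloro-1-(4,5-dibromo-1H-pyrrol-2-yl)ethanone (2.2 equiv)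
Product: 17, 4,5-dibromo-N-[(3S)-3-{3-[(1E)-3-(4,5-dibromo-1H-pyrrole-2-carboxamido)prop-1-en-1-yl]imidazo[1,2-a]pyrimidin-2-yl}-3-(imidazo[1,2-a]pyrimidin-3-yl)propyl]-1H-pyrrole-2-carboxamide
Conditions: i-Pr2NEt, DMF, rt, 12 h
Reagents that add atoms: 16, 2,2,2-trichloro-1-(4,5-dibromo-1H-pyrrol-2-yl)ethanone, O=C(c1cc(Br)c(Br)[nH]1)C(Cl)(Cl)Cl
Why: Haloform-type acylation of primary amines by a trichloromethyl ketone (loss of CHCl3) is the standard way to install bromopyrrole carboxamides, and no other N–H nucleophile is present.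

**Step 10**
Reactants: 17, the bis(imidazo[1,2-a]pyrimidine) bis-amide
Product: 18, target: 4,5-dibromo-N-[(3S)-3-(2-amino-1H-imidazol-5-yl)-3-{2-amino-4-[(1E)-3-(4,5-dibromo-1H-pyrrole-2-carboxamido)prop-1-en-1-yl]-1H-imidazol-5-yl}propyl]-1H-pyrrole-2-carboxamide
Conditions: N2H4·H2O (large excess), EtOH, 100 °C, sealed tube, degassed/Ar, 1–3 h; RP-HPLC
Reagents that add atoms: none
Why: Hydrazinolysis of imidazo[1,2-a]pyrimidines (addition to the pyrimidine ring, ring opening, extrusion of the three pyrimidine carbons with the hydrazine as pyrazole) releases the 2-aminoimidazoles, with N8 becoming the exocyclic NH2; secondary amides, the (E)-alkene under inert gas and the non-acidic stereocentre are unaffected.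

## Compound list

1 | 2-aminopyrimidine | Nc1ncccn1 | starting material
2 | 1,1,3-trichloroacetone | O=C(CCl)C(Cl)Cl | starting material
3 | 2-(dichloromethyl)imidazo[1,2-a]pyrimidine | ClC(Cl)c1cn2cccnc2n1 | intermediate
4 | imidazo[1,2-a]pyrimidine-2-carbaldehyde | O=Cc1cn2cccnc2n1 | intermediate
5 | N-iodosuccinimide | O=C1CCC(=O)N1I | starting material
6 | 3-iodoimidazo[1,2-a]pyrimidine-2-carbaldehyde | O=Cc1nc2ncccn2c1I | intermediate
7 | (triphenylphosphoranylidene)acetaldehyde | O=CC=P(c1ccccc1)(c1ccccc1)c1ccccc1 | starting material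
8 | (2E)-3-(3-iodoimidazo[1,2-a]pyrimidin-2-yl)prop-2-enal | O=C/C=C/c1nc2ncccn2c1I | intermediate
9 | imidazo[1,2-a]pyrimidine | c1cnc2nccn2c1 | starting material
10 | (3S)-3-(imidazo[1,2-a]pyrimidin-3-yl)-3-(3-iodoimidazo[1,2-a]pyrimidin-2-yl)propanal | c1cnc2ncc([C@H](CC=O)c3nc4ncccn4c3I)n2c1 | intermediate
11 | (R)-tert-butanesulfinamide | CC(C)(C)[S@@](=O)N | starting material
12 | (R)-N-[(3S)-3-(imidazo[1,2-a]pyrimidin-3-yl)-3-(3-iodoimidazo[1,2-a]pyrimidin-2-yl)propyl]-2-methylpropane-2-sulfinamide | c1cnc2ncc([C@H](CCN[S@](=O)C(C)(C)C)c3nc4ncccn4c3I)n2c1 | intermediate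
13 | tert-butyl N-[(2E)-3-(4,4,5,5-tetramethyl-1,3,2-dioxaborolan-2-yl)prop-2-en-1-yl]carbamate | CC(C)(C)OC(=O)NC/C=C/B1OC(C)(C)C(C)(C)O1 | starting material
14 | tert-butyl N-[(2E)-3-{2-[(1S)-3-{[(R)-tert-butylsulfinyl]amino}-1-(imidazo[1,2-a]pyrimidin-3-yl)propyl]imidazo[1,2-a]pyrimidin-3-yl}prop-2-en-1-yl]carbamate | c1cnc2ncc([C@H](CCN[S@](=O)C(C)(C)C)c3nc4ncccn4c3/C=C/CNC(=O)OC(C)(C)C)n2c1 | intermediate
15 | (2E)-3-{2-[(1S)-3-amino-1-(imidazo[1,2-a]pyrimidin-3-yl)propyl]imidazo[1,2-a]pyrimidin-3-yl}prop-2-en-1-amine | c1cnc2ncc([C@H](CCN)c3nc4ncccn4c3/C=C/CN)n2c1 | intermediate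
16 | 2,2,2-trichloro-1-(4,5-dibromo-1H-pyrrol-2-yl)ethanone | O=C(c1cc(Br)c(Br)[nH]1)C(Cl)(Cl)Cl | starting material
17 | 4,5-dibromo-N-[(3S)-3-{3-[(1E)-3-(4,5-dibromo-1H-pyrrole-2-carboxamido)prop-1-en-1-yl]imidazo[1,2-a]pyrimidin-2-yl}-3-(imidazo[1,2-a]pyrimidin-3-yl)propyl]-1H-pyrrole-2-carboxamide | c1cnc2ncc([C@H](CCNC(=O)c3cc(Br)c(Br)[nH]3)c3nc4ncccn4c3/C=C/CNC(=O)c3cc(Br)c(Br)[nH]3)n2c1 | intermediate
18 | (S)-target (nagelamide A structure) | Nc1ncc([C@H](CCNC(=O)c2cc(Br)c(Br)[nH]2)c2[nH]c(N)nc2/C=C/CNC(=O)c2cc(Br)c(Br)[nH]2)[nH]1 | target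

## Summary

**Total steps:** 10. **Longest linear sequence:** 10 (1 → 3 → 4 → 6 → 8 → 10 → 12 → 14 → 15 → 17 → 18).

**Three steps most likely to fail**

1. **Step 5 (proposed new asymmetric Friedel–Crafts).** Risks are low nucleophilicity of 9, acid buffering by the basic rings, and modest ee next to the ortho-iodo group. Fallback (known chemistry): make the same bond racemically by the Yonemitsu-type three-component condensation of 9, aldehyde 6 and Meldrum's acid (established for imidazo[1,2-a]pyridines and indoles). Then do decarboxylative ethanolysis and reduce/oxidise to rac-10. Resolve by preparative chiral SFC, or by separating the diastereomeric (R)-sulfinamides 12.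

2. **Step 10 (double hydrazinolysis on a hindered, fully functionalised substrate).** Fallback: reverse the endgame. Unmask both aminoimidazoles at the stage of 14 (Boc and sulfinamide tolerate hydrazine), remove the protecting groups with HCl, and finish with chemoselective bis-acylation of the two primary alkylamines by 16 (Na2CO3, DMF), as in classical oroidin endgames.

3. **Step 7 (Suzuki at C3 beside the bulky methine; protodeiodination).** Fallback: move the coupling ahead of the stereo-defining step. Couple the unhindered iodoaldehyde 6 with 13, do the Wittig homologation to the 3-alkenyl enal, and run the Friedel–Crafts step on that enal, where the alkenyl arm replaces iodine as the C3 blocking group.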